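## Retrosynthetic overview

1. The 11-acetate comes from a late swap of an 11-O-silyl group. The 13-membered lactone ring is closed by Z-selective ring-closing metathesis (C5=C6) between a C8 allyl group and a 15-O-hex-5-enoyl ester.
2. The trisubstituted cyclopentanone comes from a one-pot three-component coupling: (R)-4-silyloxycyclopentenone, an ω-chain alkenyl zincate that already carries the ester, and allyl iodide. This forms C12–C13 and C7–C8; C12 and C8 are relayed from C11.
3. The ω-chain vinyl iodide comes from Takai olefination of an α-acyloxy aldehyde. That aldehyde comes from an amine-catalysed asymmetric α-acyloxylation of (Z)-hept-4-enal with bis(hex-5-enoyl) peroxide, which sets C15 and installs the lactone chain (new step).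
4. The enone comes from oxidation of the product of an organocatalytic desymmetrising silylation of meso cis-cyclopent-4-ene-1,3-diol, which sets C11.
5. Ring order: the cyclopentane ring is present from the meso diol onward; the 13-membered lactone ring is the only ring formed, and it is formed by the metathesis.

Assumption: the silylation catalyst antipode is the one that gives the (1S,4R) monosilyl ether, and the facial sense of step 4 is taken from the benzoyl peroxide reaction of the same (S)-amine (if reversed, the (R)-amine is used).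

## Route

Step 1  
Reactants: 1 cis-cyclopent-4-ene-1,3-diol (meso)  
Product: 2 (1S,4R)-4-(tert-butyldimethylsilyloxy)cyclopent-2-en-1-ol  
Conditions: TBSCl (2 equiv), iPr2NEt (1.25 equiv), (R)-N-[(S)-3,3-dimethylbutan-2-yl]-3,3-dimethyl-2-{[(1-methylimidazol-2-yl)methyl]amino}butanamide (30 mol %), THF, −40 °C, 72 h  
Reagents that add atoms: tert-butyldimethylsilyl chloride, `CC(C)(C)[Si](C)(C)Cl`  
Why: Catalytic enantioselective silylation (desymmetrisation of a meso diol): the imidazole activates TBSCl as a Lewis base while the N–H groups hydrogen-bond the diol, so only the hydroxyl on the future C11 is silylated and the first stereocentre is set by the catalyst.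

Step 2  
Reactants: 2 (1S,4R)-4-(tert-butyldimethylsilyloxy)cyclopent-2-en-1-ol  
Product: 3 (4R)-4-(tert-butyldimethylsilyloxy)cyclopent-2-en-1-one  
Conditions: MnO2 (15 equiv), CH2Cl2, rt  
Reagents that add atoms: none  
Why: Allylic alcohol oxidation; the silyloxy carbon is untouched, so the ee of 2 is carried into the enone.

Step 3  
Reactants: 4 hex-5-enoic acid (2 equiv)  
Product: 6 bis(hex-5-enoyl) peroxide, via hex-5-eneperoxoic acid 5 (not isolated)  
Conditions: H2O2 (50 % aq., 0.55 equiv), DCC (1.1 equiv), Et2O/CH2Cl2, 0 °C, dark; filter, wash, use as a titrated solution (never concentrated to dryness)  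
Reagents that add atoms: hydrogen peroxide, `OO`  
Why: Carbodiimide-mediated double O-acylation of hydrogen peroxide (peracid first, then a second acylation) is the standard entry to aliphatic diacyl peroxides, and the unactivated terminal alkene is not epoxidised at 0 °C.

Step 4  
Reactants: 7 (4Z)-hept-4-enal (1.5 equiv); 6 bis(hex-5-enoyl) peroxide (1.0 equiv)  
Product: 8 (2S,4Z)-1-oxohept-4-en-2-yl hex-5-enoate  
Conditions: (S)-2-(triphenylmethyl)pyrrolidine (10 mol %), hydroquinone (10 mol %), THF, 0 °C; wash with aq. NaHCO3 and aq. Na2S2O3, strip excess 7, use crude at once  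
Reagents that add atoms: none  
Why: Proposed new method: the E-enamine from 7 and the bulky (S)-amine attacks one peroxide oxygen of 6 in an SN2-type displacement at O (into the O–O σ*), hex-5-enoate leaves and hydrolysis of the α-acyloxy iminium releases 8 and the amine; the CPh3 group blocks one enamine face so the C–O bond forms on the open face and sets 15S; the closest known reaction is the amine-catalysed α-benzoyloxylation of aldehydes with dibenzoyl peroxide, extended here to an aliphatic, alkene-bearing diacyl peroxide so that the transferred acyloxy group is the future lactone chain.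

Step 5  
Reactants: 8 (2S,4Z)-1-oxohept-4-en-2-yl hex-5-enoate  
Product: 9 (1E,3S,5Z)-1-iodoocta-1,5-dien-3-yl hex-5-enoate  
Conditions: CrCl2 (6 equiv), CHI3 (2 equiv), THF/1,4-dioxane (1:6), 0 °C to rt  
Reagents that add atoms: iodoform, `IC(I)I`  
Why: Takai olefination: the iodo-substituted gem-dichromium reagent adds to the aldehyde and eliminates to the E-vinyl iodide under non-basic conditions, so the α-acyloxy stereocentre is not epimerised and the ester is inert.

Step 6  
Reactants: 9 (1E,3S,5Z)-1-iodoocta-1,5-dien-3-yl hex-5-enoate; 3 (4R)-4-(tert-butyldimethylsilyloxy)cyclopent-2-en-1-one; 10 allyl iodide  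
Product: 14 (1E,3S,5Z)-1-[(1R,2R,5R)-2-allyl-5-(tert-butyldimethylsilyloxy)-3-oxocyclopentyl]octa-1,5-dien-3-yl hex-5-enoate, via alkenyllithium 11 (not isolated), via lithium alkenyl(dimethyl)zincate 12 (not isolated), via zinc enolate 13 (not isolated)  
Conditions: t-BuLi (1.95 equiv), THF/Et2O/pentane 4:1:1, −100 °C, 5 min; Me2Zn (1.0 equiv), −100 to −78 °C; 3 (0.9 equiv), THF, −78 °C, 1 h; HMPA (10 equiv), 10 (5 equiv), −78 to −40 °C, 16 h; aq. NH4Cl  
Reagents that add atoms: none  
Why: Noyori three-component coupling: iodine–lithium exchange at −100 °C outruns attack on the ester (the E-geometry also keeps the C–Li bond away from its own ester), Me2Zn converts it at once into the mild zincate, which adds 1,4 to 3 anti to the silyloxy group (sets C12), and the zinc enolate is allylated anti to the new side chain (sets C8), giving the all-trans ketone.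

Step 7  
Reactants: 14 (1E,3S,5Z)-1-[(1R,2R,5R)-2-allyl-5-(tert-butyldimethylsilyloxy)-3-oxocyclopentyl]octa-1,5-dien-3-yl hex-5-enoate  
Product: 15 (5Z,8R,11R,12R,13E,15S,17Z)-11-(tert-butyldimethylsilyloxy)-9-oxoprosta-5,13,17-trien-1,15-olide  
Conditions: Ru(NO3)(=CH-C6H4-2-OiPr)(C,C-chelating 1-(1-adamantyl)-3-mesitylimidazolidin-2-ylidene) (7.5 mol %), ClCH2CH2Cl (3 mM), 60 °C, static vacuum  
Reagents that add atoms: none  
Why: Z-selective ring-closing metathesis: only the two monosubstituted alkenes are engaged, the cyclometalated carbene ligand forces a side-bound metallacycle with both substituents syn so the 13-membered lactone closes with the 5Z alkene, and loss of ethylene drives it.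

Step 8  
Reactants: 15 (5Z,8R,11R,12R,13E,15S,17Z)-11-(tert-butyldimethylsilyloxy)-9-oxoprosta-5,13,17-trien-1,15-olide  
Product: 17 PGE3-1,15-lactone 11-acetate (target), via PGE3-1,15-lactone 16 (not isolated)  
Conditions: HF·pyridine, pyridine, THF, 0 °C to rt; then Ac2O (15 equiv), 0 °C to rt  
Reagents that add atoms: acetic anhydride, `CC(=O)OC(C)=O`  
Why: Fluoride desilylation followed in the same pot by pyridine-mediated acetylation; both events occur at oxygen so C11 keeps its configuration, and the buffered, weakly basic medium avoids β-elimination to the cyclopentenone.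

## Compound list

1 | cis-cyclopent-4-ene-1,3-diol (meso, 1R,3S) | `O[C@@H]1C=C[C@H](O)C1` | starting material  
2 | (1S,4R)-4-(tert-butyldimethylsilyloxy)cyclopent-2-en-1-ol | `O[C@@H]1C=C[C@H](O[Si](C)(C)C(C)(C)C)C1` | intermediate  
3 | (4R)-4-(tert-butyldimethylsilyloxy)cyclopent-2-en-1-one | `O=C1C=C[C@H](O[Si](C)(C)C(C)(C)C)C1` | intermediate  
4 | hex-5-enoic acid | `C=CCCCC(=O)O` | starting material  
5 | hex-5-eneperoxoic acid | `C=CCCCC(=O)OO` | intermediate (not isolated)  
6 | bis(hex-5-enoyl) peroxide | `C=CCCCC(=O)OOC(=O)CCCC=C` | intermediate  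
7 | (4Z)-hept-4-enal | `CC/C=C\CCC=O` | starting material  
8 | (2S,4Z)-1-oxohept-4-en-2-yl hex-5-enoate | `CC/C=C\C[C@@H](C=O)OC(=O)CCCC=C` | intermediate  
9 | (1E,3S,5Z)-1-iodoocta-1,5-dien-3-yl hex-5-enoate | `CC/C=C\C[C@@H](/C=C/I)OC(=O)CCCC=C` | intermediate  
10 | allyl iodide (3-iodoprop-1-ene) | `C=CCI` | starting material  
11 | [(1E,3S,5Z)-3-(hex-5-enoyloxy)octa-1,5-dien-1-yl]lithium | `CC/C=C\C[C@@H](/C=C/[Li])OC(=O)CCCC=C` | intermediate (not isolated)  
12 | lithium [(1E,3S,5Z)-3-(hex-5-enoyloxy)octa-1,5-dien-1-yl]dimethylzincate | `[Li+].CC/C=C\C[C@@H](/C=C/[Zn-](C)C)OC(=O)CCCC=C` | intermediate (not isolated)  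
13 | lithium {[(3R,4R)-4-(tert-butyldimethylsilyloxy)-3-[(1E,3S,5Z)-3-(hex-5-enoyloxy)octa-1,5-dien-1-yl]cyclopent-1-en-1-yl]oxy}dimethylzincate | `[Li+].CC/C=C\C[C@@H](/C=C/[C@H]1[C@H](O[Si](C)(C)C(C)(C)C)CC(O[Zn-](C)C)=C1)OC(=O)CCCC=C` | intermediate (not isolated)  
14 | (1E,3S,5Z)-1-[(1R,2R,5R)-2-allyl-5-(tert-butyldimethylsilyloxy)-3-oxocyclopentyl]octa-1,5-dien-3-yl hex-5-enoate | `CC/C=C\C[C@@H](/C=C/[C@H]1[C@H](O[Si](C)(C)C(C)(C)C)CC(=O)[C@@H]1CC=C)OC(=O)CCCC=C` | intermediate  
15 | (5Z,8R,11R,12R,13E,15S,17Z)-11-(tert-butyldimethylsilyloxy)-9-oxoprosta-5,13,17-trien-1,15-olide | `CC/C=C\C[C@H]1/C=C/[C@H]2[C@H](O[Si](C)(C)C(C)(C)C)CC(=O)[C@@H]2C/C=C\CCCC(=O)O1` | intermediate  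
16 | PGE3-1,15-lactone, (5Z,8R,11R,12R,13E,15S,17Z)-11-hydroxy-9-oxoprosta-5,13,17-trien-1,15-olide | `CC/C=C\C[C@H]1/C=C/[C@H]2[C@H](O)CC(=O)[C@@H]2C/C=C\CCCC(=O)O1` | intermediate (not isolated)  
17 | PGE3-1,15-lactone 11-acetate (8R,11R,12R,15S; 5Z,13E,17Z) | `CC/C=C\C[C@H]1/C=C/[C@H]2[C@H](OC(C)=O)CC(=O)[C@@H]2C/C=C\CCCC(=O)O1` | target  

## Step count and risks

Total steps: 8 (steps 6 and 8 are one-pot operations). Longest linear sequence: 6 steps (4 → 6 → 8 → 9 → 14 → 15 → 17).

**Step 4 (proposed new α-acyloxylation).** The aliphatic peroxide may oxidise the amine, decompose by a radical path, or give lower ee than dibenzoyl peroxide. Fallback with known chemistry, setting out from 7 and coming back at 9: run the established α-benzoyloxylation of 7 with dibenzoyl peroxide and the same amine to give (2S,4Z)-1-oxohept-4-en-2-yl benzoate F1. Olefinate it with CHI3/CrCl2 to (1E,3S,5Z)-1-iodoocta-1,5-dien-3-yl benzoate F2. Remove the benzoate with K2CO3 in MeOH to give (1E,3S,5Z)-1-iodoocta-1,5-dien-3-ol F3. Esterify F3 with 4 (DCC, DMAP, CH2Cl2) to reach 9. The acyl chain then enters by ordinary esterification instead of by oxygen transfer.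

**Step 6 (three-component coupling with an ester in the nucleophile).** The lithium or zincate stage may attack the ester, or the enolate may equilibrate and eliminate the silyloxy group. Fallback setting out from 9 and coming back at 14: cleave the ester of 9 (K2CO3, MeOH) to the iodo alcohol (1E,3S,5Z)-1-iodoocta-1,5-dien-3-ol F3. Protect it (TESCl, imidazole) as (1E,3S,5Z)-1-iodo-3-(triethylsilyloxy)octa-1,5-diene F4. Run the classical coupling (t-BuLi, −78 °C; Me2Zn; 3; HMPA, 10) to give (2R,3R,4R)-2-allyl-4-(tert-butyldimethylsilyloxy)-3-[(1E,3S,5Z)-3-(triethylsilyloxy)octa-1,5-dien-1-yl]cyclopentan-1-one F5. Remove only the triethylsilyl group (PPTS, MeOH, 0 °C) to give (2R,3R,4R)-2-allyl-4-(tert-butyldimethylsilyloxy)-3-[(1E,3S,5Z)-3-hydroxyocta-1,5-dien-1-yl]cyclopentan-1-one F6. Esterify F6 with 4 (DCC, DMAP) to reach 14.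

**Step 7 (Z-selective macrocyclic metathesis).** The risks are E/Z mixtures, alkene migration at the allyl ketone, and partial engagement of the 17Z alkene. Fallback by alkyne metathesis and semi-hydrogenation, setting out from 7 and 3 and coming back at 15:
- Make bis(hept-5-ynoyl) peroxide F7 from commercial hept-5-ynoic acid as in step 3.
- Use F7 in the step 4 reaction to give (2S,4Z)-1-oxohept-4-en-2-yl hept-5-ynoate F8. If step 4 itself has been replaced, esterify F3 with hept-5-ynoic acid instead.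
- Takai olefination gives (1E,3S,5Z)-1-iodoocta-1,5-dien-3-yl hept-5-ynoate F9.
- Coupling as in step 6 with 3 and commercial 1-bromobut-2-yne gives (1E,3S,5Z)-1-[(1R,2R,5R)-2-(but-2-yn-1-yl)-5-(tert-butyldimethylsilyloxy)-3-oxocyclopentyl]octa-1,5-dien-3-yl hept-5-ynoate F10.
- Ring-closing alkyne metathesis with Mo(≡C-C6H4-4-OMe)(OSiPh3)3 (5 mol %, 5 Å sieves, toluene, 80 °C) gives the cycloalkyne (8R,11R,12R,13E,15S,17Z)-11-(tert-butyldimethylsilyloxy)-9-oxoprosta-13,17-dien-5-yn-1,15-olide F11. The alkenes do not take part.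
- H2 over Pd/CaCO3 poisoned with Pb(OAc)2 and quinoline gives the 5Z alkene 15.

## Further compounds

F1 | step 4 | (2S,4Z)-1-oxohept-4-en-2-yl benzoate | `CC/C=C\C[C@@H](C=O)OC(=O)c1ccccc1`  
F2 | step 4 | (1E,3S,5Z)-1-iodoocta-1,5-dien-3-yl benzoate | `CC/C=C\C[C@@H](/C=C/I)OC(=O)c1ccccc1`  
F3 | step 4 | (1E,3S,5Z)-1-iodoocta-1,5-dien-3-ol | `CC/C=C\C[C@@H](/C=C/I)O`  
F4 | step 6 | (1E,3S,5Z)-1-iodo-3-(triethylsilyloxy)octa-1,5-diene | `CC/C=C\C[C@@H](/C=C/I)O[Si](CC)(CC)CC`  
F5 | step 6 | (2R,3R,4R)-2-allyl-4-(tert-butyldimethylsilyloxy)-3-[(1E,3S,5Z)-3-(triethylsilyloxy)octa-1,5-dien-1-yl]cyclopentan-1-one | `CC/C=C\C[C@@H](/C=C/[C@H]1[C@H](O[Si](C)(C)C(C)(C)C)CC(=O)[C@@H]1CC=C)O[Si](CC)(CC)CC`  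
F6 | step 6 | (2R,3R,4R)-2-allyl-4-(tert-butyldimethylsilyloxy)-3-[(1E,3S,5Z)-3-hydroxyocta-1,5-dien-1-yl]cyclopentan-1-one | `CC/C=C\C[C@@H](/C=C/[C@H]1[C@H](O[Si](C)(C)C(C)(C)C)CC(=O)[C@@H]1CC=C)O`  
F7 | step 7 | bis(hept-5-ynoyl) peroxide | `CC#CCCCC(=O)OOC(=O)CCCC#CC`  
F8 | step 7 | (2S,4Z)-1-oxohept-4-en-2-yl hept-5-ynoate | `CC/C=C\C[C@@H](C=O)OC(=O)CCCC#CC`  
F9 | step 7 | (1E,3S,5Z)-1-iodoocta-1,5-dien-3-yl hept-5-ynoate | `CC/C=C\C[C@@H](/C=C/I)OC(=O)CCCC#CC`  
F10 | step 7 | (1E,3S,5Z)-1-[(1R,2R,5R)-2-(but-2-yn-1-yl)-5-(tert-butyldimethylsilyloxy)-3-oxocyclopentyl]octa-1,5-dien-3-yl hept-5-ynoate | `CC/C=C\C[C@@H](/C=C/[C@H]1[C@H](O[Si](C)(C)C(C)(C)C)CC(=O)[C@@H]1CC#CC)OC(=O)CCCC#CC`  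
F11 | step 7 | (8R,11R,12R,13E,15S,17Z)-11-(tert-butyldimethylsilyloxy)-9-oxoprosta-13,17-dien-5-yn-1,15-olide | `CC/C=C\C[C@H]1/C=C/[C@H]2[C@H](O[Si](C)(C)C(C)(C)C)CC(=O)[C@@H]2CC#CCCCC(=O)O1`  
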